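The cyclohexane ring is closed last, by joining the lactone O–CH carbon (C7a of the hexahydrobenzofuranone) to the adjacent ring CH (C7) that bears the 3-hydroxyprop-1-en-2-yl group. This 2-(hydroxymethyl)homoallylic alcohol unit is the retron of a carbonyl allylation with allylic transposition. The precursor is an acyclic, unprotected γ-hydroxy-γ-lactone (masked aldehyde–acid, both anomers) whose quaternary carbon carries a symmetric 2-alkylidenepropane-1,3-diol. Pd(0)/InI umpolung converts one allylic C–OH into an allylindium, which adds to the unmasked aldehyde through a chair–chair transition state. One operation closes the ring, sets C7 and C7a trans, creates the exocyclic methylene, leaves the CH2OH and re-forms the trans-fused lactone.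

Key step: step 16

Assumption: half-ester 13, auxiliary 16, LiTMP and the chiral sulfonate-bearing imidazolinium salt of step 4 are taken as purchasable; the antipode of that ligand is chosen that delivers the (S)-configured quaternary carbon.

Step 1
Reactants: 1 tert-butyl(but-3-yn-1-yloxy)dimethylsilane
Product: 4 (2E)-5-[(tert-butyldimethylsilyl)oxy]-3-methylpent-2-en-1-ol, via alkenylalane 2 (not isolated), via aluminate complex 3 (not isolated)
Conditions: Me3Al, Cp2ZrCl2 (cat.), CH2Cl2, 0 °C to rt; n-BuLi, THF, −78 °C; (CH2O)n, rt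
Reagents that add atoms: trimethylaluminium C[Al](C)C; formaldehyde (as paraformaldehyde) C=O
Why: Zr-catalysed syn-carboalumination (Negishi) puts Me on the internal and Al on the terminal alkyne carbon, and hydroxymethylation of the ate complex with retention should give only the (E)-trisubstituted allylic alcohol.

Step 2
Reactants: 4 (2E)-5-[(tert-butyldimethylsilyl)oxy]-3-methylpent-2-en-1-ol
Product: 5 (2E)-5-[(tert-butyldimethylsilyl)oxy]-3-methylpent-2-en-1-yl diethyl phosphate
Conditions: ClP(O)(OEt)2, Et3N, DMAP (cat.), CH2Cl2, 0 °C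
Reagents that add atoms: diethyl chlorophosphate CCOP(=O)(Cl)OCC
Why: O-phosphorylation of the primary allylic alcohol gives the leaving group for allylic substitution without touching the alkene geometry.

Step 3
Reactants: 6 bis(4,4,5,5-tetramethyl-1,3,2-dioxaborolan-2-yl)methane; 7 2,2-dimethyl-1,3-dioxan-5-one
Product: 9 2-[(2,2-dimethyl-1,3-dioxan-5-ylidene)methyl]-4,4,5,5-tetramethyl-1,3,2-dioxaborolane, via lithiated diboronate 8 (not isolated)
Conditions: LiTMP, THF, 0 °C; then 7, −78 °C to rt
Reagents that add atoms: none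
Why: Boron-Wittig olefination (addition of the α-boryl carbanion to the ketone, then B–O elimination) should give the alkenylboronate, and the symmetric ketone removes any alkene-geometry issue.

Step 4
Reactants: 5 (2E)-5-[(tert-butyldimethylsilyl)oxy]-3-methylpent-2-en-1-yl diethyl phosphate; 9 2-[(2,2-dimethyl-1,3-dioxan-5-ylidene)methyl]-4,4,5,5-tetramethyl-1,3,2-dioxaborolane
Product: 10 tert-butyl{[(3S)-3-ethenyl-4-(2,2-dimethyl-1,3-dioxan-5-ylidene)-3-methylbutyl]oxy}dimethylsilane
Conditions: CuCl (5 mol %), chiral sulfonate-bearing imidazolinium salt (5.5 mol %), NaOMe (2 equiv), THF, 22 °C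
Reagents that add atoms: none
Why: NHC–Cu-catalysed enantioselective allylic substitution: methoxide-promoted B-to-Cu transfer of the alkenyl group and γ-selective (SN2′) addition to the (E)-trisubstituted allylic phosphate should create the quaternary C(Me)(vinyl) centre, its (S) configuration being set by the chiral NHC–Cu complex.

Step 5
Reactants: 10 tert-butyl{[(3S)-3-ethenyl-4-(2,2-dimethyl-1,3-dioxan-5-ylidene)-3-methylbutyl]oxy}dimethylsilane
Product: 11 (3S)-3-ethenyl-4-(2,2-dimethyl-1,3-dioxan-5-ylidene)-3-methylbutan-1-ol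
Conditions: TBAF, THF, 0 °C to rt
Reagents that add atoms: none
Why: Fluoride desilylation of the primary TBS ether leaves the acetonide, both alkenes and the quaternary centre untouched.

Step 6
Reactants: 11 (3S)-3-ethenyl-4-(2,2-dimethyl-1,3-dioxan-5-ylidene)-3-methylbutan-1-ol
Product: 12 (3S)-3-ethenyl-4-(2,2-dimethyl-1,3-dioxan-5-ylidene)-3-methylbutanal
Conditions: Dess–Martin periodinane, pyridine, CH2Cl2, 0 °C to rt
Reagents that add atoms: none
Why: Dess–Martin oxidation of the primary alcohol should give an aldehyde that has no α-stereocentre and cannot conjugate with either alkene.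

Step 7
Reactants: 13 (2S)-4-methoxy-2-methyl-4-oxobutanoic acid
Product: 14 1-tert-butyl 4-methyl (2S)-2-methylbutanedioate
Conditions: t-BuOC(=NH)CCl3, BF3·OEt2 (cat.), cyclohexane/CH2Cl2, rt
Reagents that add atoms: tert-butyl 2,2,2-trichloroacetimidate CC(C)(C)OC(=N)C(Cl)(Cl)Cl
Why: Acid-catalysed tert-butyl transfer from the trichloroacetimidate esterifies the free acid without touching the methyl ester or the α-stereocentre.

Step 8
Reactants: 14 1-tert-butyl 4-methyl (2S)-2-methylbutanedioate
Product: 15 (3S)-4-tert-butoxy-3-methyl-4-oxobutanoic acid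
Conditions: LiOH (1.1 equiv), THF/H2O, 0 °C; then dilute HCl
Reagents that add atoms: lithium hydroxide [Li+].[OH-]
Why: Saponification should be site-selective for the unhindered methyl ester because the tert-butyl ester resists acyl attack, and the stereocentre, α only to the unreactive ester, should not epimerise at 0 °C.

Step 9
Reactants: 15 (3S)-4-tert-butoxy-3-methyl-4-oxobutanoic acid; 16 (4R)-4-benzyl-1,3-thiazolidine-2-thione
Product: 17 tert-butyl (2S)-4-[(4R)-4-benzyl-2-thioxo-1,3-thiazolidin-3-yl]-2-methyl-4-oxobutanoate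
Conditions: EDC·HCl, DMAP (cat.), CH2Cl2, 0 °C to rt
Reagents that add atoms: none
Why: Carbodiimide/DMAP N-acylation (Steglich type) attaches the auxiliary to the CH2-side carbonyl, the existing stereocentre being remote from the activated acyl group.

Step 10
Reactants: 17 tert-butyl (2S)-4-[(4R)-4-benzyl-2-thioxo-1,3-thiazolidin-3-yl]-2-methyl-4-oxobutanoate; 12 (3S)-3-ethenyl-4-(2,2-dimethyl-1,3-dioxan-5-ylidene)-3-methylbutanal
Product: 19 tert-butyl (2S,3R,4S,6S)-3-{[(4R)-4-benzyl-2-thioxo-1,3-thiazolidin-3-yl]carbonyl}-6-ethenyl-7-(2,2-dimethyl-1,3-dioxan-5-ylidene)-4-hydroxy-2,6-dimethylheptanoate, via titanium enolate 18 (not isolated)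
Conditions: TiCl4 (1.05 equiv), i-Pr2NEt (1.1 equiv), NMP (2 equiv), CH2Cl2, −78 °C; then 12, −78 °C
Reagents that add atoms: none
Why: In this auxiliary-controlled titanium aldol of an N-acylthiazolidinethione (Evans-syn sense), the (Z)-enolate reacts through a non-chelated Zimmerman–Traxler chair on the face away from the benzyl group, which should set the 3,4-syn pair as (3R,4S), while the bulky tert-butyl ester keeps the aldolate from lactonising.

Step 11
Reactants: 20 methyl (2R)-3-hydroxy-2-methylpropanoate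
Product: 21 methyl (2R)-3-[(tert-butyldimethylsilyl)oxy]-2-methylpropanoate
Conditions: TBSCl, imidazole, DMF, rt
Reagents that add atoms: tert-butyldimethylsilyl chloride CC(C)(C)[Si](C)(C)Cl
Why: Silylation of the primary alcohol of the Roche ester protects it for the later esterification.

Step 12
Reactants: 21 methyl (2R)-3-[(tert-butyldimethylsilyl)oxy]-2-methylpropanoate
Product: 22 (2R)-3-[(tert-butyldimethylsilyl)oxy]-2-methylpropanoic acid
Conditions: LiOH, THF/MeOH/H2O, 0 °C; then dilute HCl to pH 4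
Reagents that add atoms: lithium hydroxide [Li+].[OH-]
Why: Cold saponification should give the acid with the C2 configuration retained and without β-elimination of the silyloxy group.

Step 13
Reactants: 19 tert-butyl (2S,3R,4S,6S)-3-{[(4R)-4-benzyl-2-thioxo-1,3-thiazolidin-3-yl]carbonyl}-6-ethenyl-7-(2,2-dimethyl-1,3-dioxan-5-ylidene)-4-hydroxy-2,6-dimethylheptanoate; 22 (2R)-3-[(tert-butyldimethylsilyl)oxy]-2-methylpropanoic acid
Product: 23 tert-butyl (2S,3R,4S,6S)-3-{[(4R)-4-benzyl-2-thioxo-1,3-thiazolidin-3-yl]carbonyl}-4-{[(2R)-3-[(tert-butyldimethylsilyl)oxy]-2-methylpropanoyl]oxy}-6-ethenyl-7-(2,2-dimethyl-1,3-dioxan-5-ylidene)-2,6-dimethylheptanoate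
Conditions: EDC·HCl, DMAP, CH2Cl2, 0 °C to rt
Reagents that add atoms: none
Why: Steglich esterification of the secondary C4 hydroxyl touches no stereocentre, and the near-neutral conditions should avoid retro-aldol and β-elimination.

Step 14
Reactants: 23 tert-butyl (2S,3R,4S,6S)-3-{[(4R)-4-benzyl-2-thioxo-1,3-thiazolidin-3-yl]carbonyl}-4-{[(2R)-3-[(tert-butyldimethylsilyl)oxy]-2-methylpropanoyl]oxy}-6-ethenyl-7-(2,2-dimethyl-1,3-dioxan-5-ylidene)-2,6-dimethylheptanoate
Product: 24 tert-butyl (2S,3R,4S,6S)-4-{[(2R)-3-[(tert-butyldimethylsilyl)oxy]-2-methylpropanoyl]oxy}-6-ethenyl-7-(2,2-dimethyl-1,3-dioxan-5-ylidene)-3-formyl-2,6-dimethylheptanoate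
Conditions: i-Bu2AlH (1.2 equiv), CH2Cl2, −78 °C; Rochelle-salt work-up
Reagents that add atoms: none
Why: Reductive cleavage of the highly electrophilic N-acylthiazolidinethione by DIBAL-H at −78 °C should stop at a stable aluminium hemithioaminal that releases the aldehyde on work-up, while both hindered esters survive and the α-centre is not epimerised.

Step 15
Reactants: 24 tert-butyl (2S,3R,4S,6S)-4-{[(2R)-3-[(tert-butyldimethylsilyl)oxy]-2-methylpropanoyl]oxy}-6-ethenyl-7-(2,2-dimethyl-1,3-dioxan-5-ylidene)-3-formyl-2,6-dimethylheptanoate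
Product: 25 (1S,3S)-3-ethenyl-6-hydroxy-5-(hydroxymethyl)-1-[(3R,4S)-2-hydroxy-4-methyl-5-oxooxolan-3-yl]-3-methylhex-4-en-1-yl (2R)-3-hydroxy-2-methylpropanoate (both lactol anomers)
Conditions: TFA/CH2Cl2/H2O (5:5:1), 0 °C to rt; toluene co-evaporation
Reagents that add atoms: none
Why: Aqueous acidolysis should remove the tert-butyl ester (alkyl–oxygen cleavage), the acetonide and the TBS ether at once, and the freed aldehyde–acid closes to the 5-hydroxy-γ-lactone, which shields the β-acyloxy aldehyde from elimination and epimerisation.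

Step 16
Reactants: 25 (1S,3S)-3-ethenyl-6-hydroxy-5-(hydroxymethyl)-1-[(3R,4S)-2-hydroxy-4-methyl-5-oxooxolan-3-yl]-3-methylhex-4-en-1-yl (2R)-3-hydroxy-2-methylpropanoate (both lactol anomers)
Product: 28 (3S,3aR,4S,6S,7R,7aR)-6-ethenyl-7-(3-hydroxyprop-1-en-2-yl)-3,6-dimethyl-2-oxooctahydro-1-benzofuran-4-yl (2R)-3-hydroxy-2-methylpropanoate, via allylindium species 26 (not isolated), via seco hydroxy acid 27 (not isolated)
Conditions: Pd(PPh3)4 (5 mol %), InI (1.5 equiv), THF/H2O (4:1), rt; then dilute HCl (pH 2–3)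
Reagents that add atoms: none
Why: Ring–chain tautomerism of the 5-hydroxy-γ-lactone exposes the aldehyde–acid, while Pd(0) ionises one of the two equivalent allylic C–OH bonds of the alkylidene-1,3-diol and InI reduces the π-allyl complex to σ-allylindium(III) 26, which adds to the aldehyde through its substituted (γ) terminus in a closed six-membered transition state; the γ-hydroxy acid 27 then lactonises. The closest known reaction type is the Pd-catalysed umpolung (Barbier-type) carbonyl allylation with allylic alcohols mediated by InI, whose intramolecular variants give 2-alkenylcycloalkanols. The carbocycle closes in a 6-exo-trig sense at the C=O (γ-attack gives the six-membered ring, α-attack would need an eight-membered one), and the lactone then closes by 5-exo-trig acyl substitution. C7a and C7 are set in a chair–chair (trans-decalin-like) array with the C3a and C4 substituents equatorial: an axial aldehyde oxygen would clash 1,3-diaxially with the axial C6 methyl group, and the allylindium reacts as the isomer with CH2–In trans to the quaternary carbon, so that O and the propenyl group both end up equatorial (7,7a-trans and 3a,7a-trans). The step needs chemoselectivity for the aldehyde over the ester and lactone carbonyls (intrinsic to allylindium), single ionisation (the two CH2OH arms are equivalent and InI is limiting) and stereoconvergence, which should hold because both lactol anomers and both allylindium geometries equilibrate before the irreversible C–C bond formation.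

Compound list
1 | tert-butyl(but-3-yn-1-yloxy)dimethylsilane | C#CCCO[Si](C)(C)C(C)(C)C | starting material
2 | dimethyl[(1E)-4-(tert-butyldimethylsilyloxy)-2-methylbut-1-enyl]alane | C[Al](C)/C=C(\C)CCO[Si](C)(C)C(C)(C)C | intermediate
3 | lithium butyl(dimethyl)[(1E)-4-(tert-butyldimethylsilyloxy)-2-methylbut-1-enyl]aluminate | [Li+].CCCC[Al-](C)(C)/C=C(\C)CCO[Si](C)(C)C(C)(C)C | intermediate
4 | (2E)-5-[(tert-butyldimethylsilyl)oxy]-3-methylpent-2-en-1-ol | OC/C=C(\C)CCO[Si](C)(C)C(C)(C)C | intermediate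
5 | (2E)-5-[(tert-butyldimethylsilyl)oxy]-3-methylpent-2-en-1-yl diethyl phosphate | CCOP(=O)(OCC)OC/C=C(\C)CCO[Si](C)(C)C(C)(C)C | intermediate
6 | bis(4,4,5,5-tetramethyl-1,3,2-dioxaborolan-2-yl)methane | CC1(C)OB(CB2OC(C)(C)C(C)(C)O2)OC1(C)C | starting material
7 | 2,2-dimethyl-1,3-dioxan-5-one | CC1(C)OCC(=O)CO1 | starting material
8 | [bis(4,4,5,5-tetramethyl-1,3,2-dioxaborolan-2-yl)methyl]lithium | [Li]C(B1OC(C)(C)C(C)(C)O1)B1OC(C)(C)C(C)(C)O1 | intermediate
9 | 2-[(2,2-dimethyl-1,3-dioxan-5-ylidene)methyl]-4,4,5,5-tetramethyl-1,3,2-dioxaborolane | CC1(C)OCC(=CB2OC(C)(C)C(C)(C)O2)CO1 | intermediate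
10 | tert-butyl{[(3S)-3-ethenyl-4-(2,2-dimethyl-1,3-dioxan-5-ylidene)-3-methylbutyl]oxy}dimethylsilane | C=C[C@](C)(CCO[Si](C)(C)C(C)(C)C)C=C1COC(C)(C)OC1 | intermediate
11 | (3S)-3-ethenyl-4-(2,2-dimethyl-1,3-dioxan-5-ylidene)-3-methylbutan-1-ol | C=C[C@](C)(CCO)C=C1COC(C)(C)OC1 | intermediate
12 | (3S)-3-ethenyl-4-(2,2-dimethyl-1,3-dioxan-5-ylidene)-3-methylbutanal | C=C[C@](C)(CC=O)C=C1COC(C)(C)OC1 | intermediate
13 | (2S)-4-methoxy-2-methyl-4-oxobutanoic acid | OC(=O)[C@@H](C)CC(=O)OC | starting material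
14 | 1-tert-butyl 4-methyl (2S)-2-methylbutanedioate | CC(C)(C)OC(=O)[C@@H](C)CC(=O)OC | intermediate
15 | (3S)-4-tert-butoxy-3-methyl-4-oxobutanoic acid | CC(C)(C)OC(=O)[C@@H](C)CC(=O)O | intermediate
16 | (4R)-4-benzyl-1,3-thiazolidine-2-thione | S=C1N[C@H](Cc2ccccc2)CS1 | starting material
17 | tert-butyl (2S)-4-[(4R)-4-benzyl-2-thioxo-1,3-thiazolidin-3-yl]-2-methyl-4-oxobutanoate | CC(C)(C)OC(=O)[C@@H](C)CC(=O)N1C(=S)SC[C@H]1Cc1ccccc1 | intermediate
18 | trichlorotitanium (Z)-enolate of 17 | CC(C)(C)OC(=O)[C@@H](C)/C=C(\O[Ti](Cl)(Cl)Cl)N1C(=S)SC[C@H]1Cc1ccccc1 | intermediate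
19 | tert-butyl (2S,3R,4S,6S)-3-{[(4R)-4-benzyl-2-thioxo-1,3-thiazolidin-3-yl]carbonyl}-6-ethenyl-7-(2,2-dimethyl-1,3-dioxan-5-ylidene)-4-hydroxy-2,6-dimethylheptanoate | C=C[C@](C)(C[C@H](O)[C@@H]([C@H](C)C(=O)OC(C)(C)C)C(=O)N1C(=S)SC[C@H]1Cc1ccccc1)C=C1COC(C)(C)OC1 | intermediate
20 | methyl (2R)-3-hydroxy-2-methylpropanoate | COC(=O)[C@H](C)CO | starting material
21 | methyl (2R)-3-[(tert-butyldimethylsilyl)oxy]-2-methylpropanoate | COC(=O)[C@H](C)CO[Si](C)(C)C(C)(C)C | intermediate
22 | (2R)-3-[(tert-butyldimethylsilyl)oxy]-2-methylpropanoic acid | OC(=O)[C@H](C)CO[Si](C)(C)C(C)(C)C | intermediate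
23 | 19 acylated at the C4 oxygen with the (2R)-3-silyloxy-2-methylpropanoyl group | C=C[C@](C)(C[C@H](OC(=O)[C@H](C)CO[Si](C)(C)C(C)(C)C)[C@@H]([C@H](C)C(=O)OC(C)(C)C)C(=O)N1C(=S)SC[C@H]1Cc1ccccc1)C=C1COC(C)(C)OC1 | intermediate
24 | tert-butyl (2S,3R,4S,6S)-4-{[(2R)-3-[(tert-butyldimethylsilyl)oxy]-2-methylpropanoyl]oxy}-6-ethenyl-7-(2,2-dimethyl-1,3-dioxan-5-ylidene)-3-formyl-2,6-dimethylheptanoate | C=C[C@](C)(C[C@H](OC(=O)[C@H](C)CO[Si](C)(C)C(C)(C)C)[C@@H]([C@H](C)C(=O)OC(C)(C)C)C=O)C=C1COC(C)(C)OC1 | intermediate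
25 | 5-hydroxy-γ-lactone (masked aldehyde–acid) with free alkylidene-1,3-diol and free side-chain hydroxyl, both lactol anomers | C=C[C@](C)(C[C@H](OC(=O)[C@H](C)CO)[C@@H]1C(O)OC(=O)[C@H]1C)C=C(CO)CO | intermediate
26 | open-chain aldehyde–acid carrying the σ-allylindium(III) unit (drawn as the hydroxide iodide, CH2–In trans to the quaternary carbon) | O=C[C@H]([C@H](C)C(=O)O)[C@@H](OC(=O)[C@H](C)CO)C[C@@](C)(C=C)/C=C(\CO)C[In](O)I | intermediate
27 | seco hydroxy acid of 28 (lactone open, all centres as in 28) | C=C[C@]1(C)C[C@H](OC(=O)[C@H](C)CO)[C@@H]([C@H](C)C(=O)O)[C@H](O)[C@H]1C(=C)CO | intermediate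
28 | (3S,3aR,4S,6S,7R,7aR)-6-ethenyl-7-(3-hydroxyprop-1-en-2-yl)-3,6-dimethyl-2-oxooctahydro-1-benzofuran-4-yl (2R)-3-hydroxy-2-methylpropanoate | C=C[C@]1(C)C[C@H](OC(=O)[C@H](C)CO)[C@@H]2[C@H](OC(=O)[C@H]2C)[C@H]1C(=C)CO | target

Total step count: 16. Longest linear sequence: 10 steps (1, 2, 4, 5, 6, 10, 13, 14, 15, 16).

Steps most likely to fail

Step 16. The hindered allylic C–OH may ionise slowly, the product's remaining allylic alcohol may be ionised and reduced further, or reaction through the cyclic lactol form may erode the trans ring fusion. The fallback sets out from 24 and comes back at 28. Me2AlCl in CH2Cl2 at −78 °C should effect a type-I carbonyl-ene cyclisation through the same all-equatorial chair; the only allylic hydrogens are on the dioxane CH2 groups, so the product is the cyclohexanol with a 4H-1,3-dioxin enol ether F1. Aqueous TFA should then hydrolyse the enol acetal, dehydrate the resulting β-hydroxy aldehyde, lactonise the tert-butyl ester and remove the TBS group, giving the enal lactone F2. Luche reduction (NaBH4, CeCl3·7H2O, MeOH, −40 °C) of F2 gives 28.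

Step 4. Transmetalation of the β,β-disubstituted alkenylboronate may be slow, and site selectivity (SN2′ versus SN2) or facial selectivity at the quaternary carbon may be poor. The fallback sets out from 7 and comes back at 19. Horner–Wadsworth–Emmons reaction of 7 with triethyl 3-methyl-4-phosphonocrotonate gives the dienoate F3, and DIBAL-H reduction gives the dienol F4. Hg(OAc)2-catalysed exchange with ethyl vinyl ether gives the allyl vinyl ether F5, and thermal Claisen rearrangement (toluene, 120 °C) gives the racemic aldehyde F6. Used in step 10, F6 gives 19 together with its epimer at the quaternary carbon F7; the two are diastereomers and are separated by chromatography.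

Step 15. Strong acid acting on the still-acyclic aldehyde may trigger Prins-type closure, ionisation of the allylic alcohols or β-elimination of the acyloxy group. The fallback sets out from 24 and comes back at 28. Selective acetonide hydrolysis (CeCl3·7H2O, oxalic acid, MeCN, rt) gives the aldehyde diol F8, with tert-butyl ester and TBS ether retained. The Pd(PPh3)4/InI cyclisation of step 16 is then run on F8 to give the cyclised hydroxy ester F9. Acid treatment of the cyclic material (TFA/CH2Cl2/H2O, 0 °C) lactonises and desilylates F9 to 28.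

Further compounds
F1 | step 16 | ene adduct: cyclohexanol with 2,2-dimethyl-4H-1,3-dioxin-5-yl group at C7, tert-butyl ester and TBS ether retained | C=C[C@]1(C)C[C@H](OC(=O)[C@H](C)CO[Si](C)(C)C(C)(C)C)[C@@H]([C@H](C)C(=O)OC(C)(C)C)[C@H](O)[C@H]1C1=COC(C)(C)OC1
F2 | step 16 | enal lactone: 28 with the CH2OH oxidised to CHO (3-oxoprop-1-en-2-yl group) | C=C[C@]1(C)C[C@H](OC(=O)[C@H](C)CO)[C@@H]2[C@H](OC(=O)[C@H]2C)[C@H]1C(=C)C=O
F3 | step 4 | ethyl (2E)-4-(2,2-dimethyl-1,3-dioxan-5-ylidene)-3-methylbut-2-enoate | CCOC(=O)/C=C(\C)C=C1COC(C)(C)OC1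
F4 | step 4 | (2E)-4-(2,2-dimethyl-1,3-dioxan-5-ylidene)-3-methylbut-2-en-1-ol | OC/C=C(\C)C=C1COC(C)(C)OC1
F5 | step 4 | 5-[(2E)-4-(ethenyloxy)-2-methylbut-2-en-1-ylidene]-2,2-dimethyl-1,3-dioxane | C=COC/C=C(\C)C=C1COC(C)(C)OC1
F6 | step 4 | racemic 3-ethenyl-4-(2,2-dimethyl-1,3-dioxan-5-ylidene)-3-methylbutanal | C=CC(C)(CC=O)C=C1COC(C)(C)OC1
F7 | step 4 | (6R)-epimer of 19 | C=C[C@@](C)(C[C@H](O)[C@@H]([C@H](C)C(=O)OC(C)(C)C)C(=O)N1C(=S)SC[C@H]1Cc1ccccc1)C=C1COC(C)(C)OC1
F8 | step 15 | aldehyde 24 with the acetonide removed (free alkylidene-1,3-diol) | C=C[C@](C)(C[C@H](OC(=O)[C@H](C)CO[Si](C)(C)C(C)(C)C)[C@@H]([C@H](C)C(=O)OC(C)(C)C)C=O)C=C(CO)CO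
F9 | step 15 | cyclised hydroxy tert-butyl ester with TBS ether retained (seco form of 28) | C=C[C@]1(C)C[C@H](OC(=O)[C@H](C)CO[Si](C)(C)C(C)(C)C)[C@@H]([C@H](C)C(=O)OC(C)(C)C)[C@H](O)[C@H]1C(=C)CO
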